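A one-step world charges one nucleophile per turnover, so the grey run, with 1.1 equiv, has enough for its whole electrophile. Yet at 25.0 h it has reacted 49.6%, while amber, with 5.1 equiv, has reacted 99.8%.

all flasks: electrophile 20 mM

|  | nucleophile | solid base | remark | time |
|---|---|---|---|---|
| grey | 1.1 equiv (fed, over 10 h) | 0.80 equiv | run made earlier |  |
| amber | 5.1 equiv (fed, over 10 h) | 0.80 equiv | run made earlier |  |
| dusk | 0.800 equiv (fed, over 10 h) | 0.800 equiv |  | 2.0 d |
| noon | 1.60 equiv (fed, over 10 h) | 0.800 equiv |  | 2.0 d |
| summer | 3.20 equiv (fed, over 10 h) | 0.800 equiv |  | 2.0 d |

- grey (time / h: electrophile / %, target / %): 2.00: 98.6, 2.0; 3.00: 96.7, 3.0; 5.00: 91.5, 8.1; 8.00: 81.4, 17.7; 15.0: 61.8, 37.9; 25.0: 50.4, 49.1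
- amber (time / h: electrophile / %, target / %): 1.50: 96.1, 4.7; 5.00: 66.3, 33.2; 8.00: 37.4, 63.2; 12.0: 12.4, 87.3; 20.0: 1.6, 98.3; 25.0: 0.2, 99.2

(standard deviation of a reading: 0.5 percentage points)

- as a solid, counted per litre of solution: solid base
- what was read earlier has a scatter of 0.5 percentage points, one standard deviation
- candidate steps: acid set free + free base <-> salt of the base; electrophile + nucleophile -> acid set free + target; acid set free + target -> side product; solid base <-> free base; nucleophile + acid set free <-> protonated nucleophile
- at the start none of the solid base is in solution

* part of the electrophile that has reacted at the end, dusk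
* part of the electrophile that has reacted at the end, noon
* part of the electrophile that has reacted at the end, summer
* what raising the equivalents of nucleophile from its lowest to its highest value here does to the part of the electrophile that has reacted (changes below 5 percentage points count as none) (it falls / no change / it rises)

To whoever takes the bench: dusk, noon and summer start with electrophile and solid base in the flask, and nucleophile goes in over 10 h. Each turnover sets free one acid, and we count that acid as parking a second nucleophile as protonated nucleophile. That gives dusk 40.0%: the paid-for part, half the equivalents of nucleophile, as a share of the electrophile charged. Grey's paid-for part is 55.0%, which stands close to its reading. Noon's is 80.0%, and in dusk we take nucleophile as the limiting reagent. Summer's is 160%, past the whole charge, so we expect it near complete. Leave the nucleophile charges as they are, since in our count they pay for the turnovers.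

The forecast says 45%, 77% and 99%, and of the reacted part, it rises. It stands above our count in dusk and below it in noon, holding that “The solid base rescues it only slowly”.

The flasks give 44.2%, 77.2% and 99.4%, and of the reacted part, it rises, by 55 percentage points from dusk to summer, because of the larger equivalents of nucleophile.

    acid set free + free base ⇌ salt of the base, settled at all times (K = 14000 M⁻¹)
    electrophile + nucleophile → acid set free + target (k = 4.09 M⁻¹ h⁻¹)
    acid set free + target → side product (k = 17.0 M⁻¹ h⁻¹)
    solid base ⇌ free base, rate k4*(cs4 - [free base]) while solid is left; crystals form when [free base] > cs4 (solubility = 4.90 mM, k = 0.0197 h⁻¹)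
    nucleophile + acid set free ⇌ protonated nucleophile, settled at all times (K = 69000 M⁻¹)

Dusk ends 4.2 points past its paid-for 40.0%. Without the parking, dusk reaches 66.8%, and left until 20.0 d it reaches 72.7%, so the parking and the length of the run together hold it at 44.2%.

For the neighbour of dusk with 0.200 equiv of nucleophile, the paid-for part is 10.0%. That flask reacts 13.5%, again past its count.

All runs stem from a simulated flask from invented constants; scatter was added.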